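The runs stem from a simulated flask from invented constants, and the scatter is random.

Start from the late end of the grey flask, the one asked about. From 30.0 min to 40.0 min J gains 13 percentage points, about the 13 points of the step before, while L is fed steadily. Multiply that slope by the dosing time and divide by the equivalents to get 0.335, the fraction of fed L that ends as J: the capture share. The blue run, fed at twice the rate, reads 0.191.

the same everywhere: E 0.041 M

| charge | L | remark | time |
|---|---|---|---|
| grey | 2 equiv (fed, over 50 min) | the very flask that is asked about, followed so far |  |
| blue | 4 equiv (fed, over 50 min) | run made earlier |  |
| flask | 2.00 equiv (fed, over 50 min) |  | 1.5 h |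

- grey (time / min: J / %): 2.00: 0.3; 6.00: 3.0; 10.0: 6.7; 15.0: 13.4; 20.0: 20.5; 30.0: 33.2; 40.0: 46.6
- blue (time / min: J / %): 2.00: 0.1; 6.00: 5.1; 10.0: 10.7; 15.0: 19.3; 20.0: 26.5; 30.0: 42.9; 40.0: 58.2

(readings scatter by 0.5 percentage points)

1. why nothing more happens at 1.5 h, or that something still does (for what has run out or reacted, a solid counts together with what of it has only dissolved) (it is still moving / all of E has reacted)
2. the J standing at 1.5 h, as a percentage of the E charged

- E is a solid; its amount is given per volume of the solution
- at the start none of E is in solution
- what has only dissolved of E counts as not reacted
- the reaction counts as stopped when no species that holds the E changes by six tenths of a point or more over the second half of the time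

Now bound the grey flask, counting the fraction of E left unconverted. In one extreme, uncaptured L stays and keeps reacting, so the fraction left falls to none. In the other, uncaptured L is lost at once, so L acts as the limiting reagent and J stops when the feed stops: the late line carried from 40.0 min to 50 min reaches 60.0%, and 40.0% stays unconverted. My own reckoning sits at the second extreme, since a growing stock of L should steepen the line and the two steps match. On that line J stands near 53.3% at half the time, so the grey flask still counts as moving.

The forecast, made by someone else, also says it is still moving, but puts J at 90% (81% to 98%), 30 points above my figure, reading that “J formation is mostly limited by E dissolving”.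

The grey flask gives it is still moving, with J 65.2%, higher than my 60.0%, a share over the whole charge of 0.326 against the late 0.335.

    D + L → J (k = 0.460 L mol⁻¹ s⁻¹)
    E ⇌ D, rate k2*(cs2 - [D]) while solid is left; crystals form when [D] > cs2 (solubility = 18.0 mM, k = 6.74 × 10⁻⁴ s⁻¹)
    L → G (k = 0.00364 s⁻¹)

In grey, J rose from 53.9% at 0.750 h, L stands at 0% at 1.5 h, and D holds 34.8%. Now charge a neighbouring flask with 0.10 M of E at the same equivalents. Its L feed per minute is 1.22 times blue's, so take blue's share 0.191 rather than grey's 0.335; applied to the whole charge, with the early lag uncounted, that gives J near 38.3%. That neighbouring flask gives J 35.0%, with L at 0% and 51.1% of E still solid.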